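**Strategy.** The dimer is cut at the interflavan bond (C4 of the upper unit to C6 of the lower unit) into two flavan units of opposite C2 configuration, each traced to the Luche alcohol of a 2'-hydroxychalcone. The key step closes ring C of the upper unit by joining the ring A phenol oxygen O1 to C2, the benzylic carbon that carries ring B: a chiral N-triflylphosphoramide ionises the alcohol to an o-quinone methide whose oxa-6π closure gives the (2S)-flav-3-ene. It exploits the O1–C8a–C4a–C4–C3–C2 array as a 1-oxatriene and leaves the C3=C4 alkene, from which C3 and C4 are set by relay. A C6 bromine blocks self-condensation of the upper unit in the coupling.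

Key step: step 5

Remarks on the chemistry.
- Flavan numbering is used (O1, C2, C3, C4, C4a, C5–C8, C8a). "Upper unit" is the 4-arylflavan-3-ol, "lower unit" the flavan-3,4-diol.
- In each of steps 5 and 10 the phosphoramide is used as the enantiomer that delivers the drawn chromene.
- The CIP label of C2 changes between chromene and chroman (2S to 2R in the upper unit, 2R to 2S in the lower unit), and that of the lower C3 changes between diol and carbonate. The arrangement in space does not change in either case.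

**Step 1**
Reactants: 1 1-(2,3,4-trihydroxyphenyl)ethanone (gallacetophenone)
Product: 2 1-[3,4-bis(benzyloxy)-2-hydroxyphenyl]ethanone
Conditions: BnBr (2.1 equiv), K2CO3, acetone, reflux
Reagents that add atoms: benzyl bromide, BrCc1ccccc1
Why: Williamson etherification in which the 2-hydroxyl, held in a hydrogen bond to the ketone, is the least reactive, so two equivalents of benzyl bromide should take the 4- and 3-hydroxyls only.

**Step 2**
Reactants: 2 1-[3,4-bis(benzyloxy)-2-hydroxyphenyl]ethanone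
Product: 3 1-[3,4-bis(benzyloxy)-5-bromo-2-hydroxyphenyl]ethanone
Conditions: NBS (1.05 equiv), MeCN, 0 °C to rt, dark
Reagents that add atoms: N-bromosuccinimide, O=C1CCC(=O)N1Br
Why: Electrophilic aromatic bromination, which should take place at C5 only, the one free position that is para to the free 2-hydroxyl, ortho to the 4-benzyloxy group and meta to the acetyl group; this bromine becomes C6 of the upper flavan unit, where it blocks the nucleophilic site of ring A until the last step.

**Step 3**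
Reactants: 3 1-[3,4-bis(benzyloxy)-5-bromo-2-hydroxyphenyl]ethanone; 4 4-(benzyloxy)benzaldehyde
Product: 5 (E)-1-[3,4-bis(benzyloxy)-5-bromo-2-hydroxyphenyl]-3-[4-(benzyloxy)phenyl]prop-2-en-1-one
Conditions: KOH (50% aq.), EtOH, rt
Reagents that add atoms: none
Why: Claisen–Schmidt condensation of a methyl ketone with a non-enolisable aldehyde, the E enone arising by E1cB dehydration and the strong base keeping the 2'-hydroxychalcone open as its phenoxide.

**Step 4**
Reactants: 5 (E)-1-[3,4-bis(benzyloxy)-5-bromo-2-hydroxyphenyl]-3-[4-(benzyloxy)phenyl]prop-2-en-1-one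
Product: 6 (E)-1-[3,4-bis(benzyloxy)-5-bromo-2-hydroxyphenyl]-3-[4-(benzyloxy)phenyl]prop-2-en-1-ol (racemic)
Conditions: NaBH4, CeCl3·7H2O, MeOH/THF, −40 °C; cold NaHCO3 aq.; used crude
Reagents that add atoms: none
Why: Luche reduction directs hydride to the carbonyl carbon (1,2-addition), and the racemic carbinol centre is of no consequence because it is erased on ionisation in step 5.

**Step 5**
Reactants: 6 (E)-1-[3,4-bis(benzyloxy)-5-bromo-2-hydroxyphenyl]-3-[4-(benzyloxy)phenyl]prop-2-en-1-ol
Product: 8 (2S)-7,8-bis(benzyloxy)-2-[4-(benzyloxy)phenyl]-6-bromo-2H-chromene, via bromo o-quinone methide 7 (not isolated)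
Conditions: 3,3'-bis(2,4,6-triisopropylphenyl)-1,1'-binaphthyl-2,2'-diyl N-triflylphosphoramide (5 mol %; the antipode that gives the (2S)-chromene), toluene, −78 °C; then Et3N
Reagents that add atoms: none
Why: The acid protonates the benzylic, allylic hydroxyl of 6, which leaves with help from the ortho hydroxyl and the para benzyloxy group to give o-quinone methide 7, held to the chiral phosphoramide as a hydrogen-bonded contact ion pair; O1 then bonds to C2 in a disrotatory oxa-6π electrocyclisation of the O1=C8a–C4a=C4–C3=C2 oxatriene, the same event as a 6-endo-trig capture of the 1,3-diarylallyl cation by the phenol oxygen. The closest known reaction type is the chiral N-triflylphosphoramide-catalysed asymmetric allylic substitution of o-hydroxyaryl allylic alcohols to 2H-chromenes through a chiral contact ion pair. The single ring closed is the 2H-pyran ring C, and closure at C2 is the only option because attack at C4 would give a four-membered ring. The new stereocentre C2 is set by the catalyst alone, since 7 is achiral: the acid bound at O1 selects one of the two helical s-cis conformers of the oxatriene and with it the face of C2. The step needs enantioselectivity and a configurationally stable product; the low temperature, the non-polar solvent and the amine quench before warming should suppress the uncatalysed closure and the re-ionisation of the C2–O1 bond that would racemise 8, and the C6 bromine lies outside the reacting array. The C3=C4 alkene left by the closure is the handle for the later stereocentres of this unit.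

**Step 6**
Reactants: 8 (2S)-7,8-bis(benzyloxy)-2-[4-(benzyloxy)phenyl]-6-bromo-2H-chromene
Product: 9 (2R,3S,4R)-7,8-bis(benzyloxy)-2-[4-(benzyloxy)phenyl]-3,6-dibromo-3,4-dihydro-2H-chromen-4-ol (2,3-trans-3,4-trans)
Conditions: NBS, NaHCO3, THF/H2O, 0 °C, dark
Reagents that add atoms: N-bromosuccinimide, O=C1CCC(=O)N1Br; water, O
Why: Bromohydrin formation in which bromine should add to C3 on the face anti to the C2 aryl group and water should capture the C4 benzylic cation (stabilised by the para benzyloxy group) anti to bromine, setting C3 and C4 by substrate control.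

**Step 7**
Reactants: 9 (2R,3S,4R)-7,8-bis(benzyloxy)-2-[4-(benzyloxy)phenyl]-3,6-dibromo-3,4-dihydro-2H-chromen-4-ol
Product: 10 (2R,3R,4R)-7,8-bis(benzyloxy)-2-[4-(benzyloxy)phenyl]-6-bromo-3,4-epoxy-3,4-dihydro-2H-chromene (epoxide cis to the 2-aryl group)
Conditions: NaH, THF, 0 °C; filtered and used at once
Reagents that add atoms: none
Why: Intramolecular Williamson (SN2) closure in which the C4 alkoxide displaces the C3 bromide with inversion, placing the epoxide on the face cis to the 2-aryl group, the face that direct epoxidation would not reach.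

**Step 8**
Reactants: 2 1-[3,4-bis(benzyloxy)-2-hydroxyphenyl]ethanone; 4 4-(benzyloxy)benzaldehyde
Product: 11 (E)-1-[3,4-bis(benzyloxy)-2-hydroxyphenyl]-3-[4-(benzyloxy)phenyl]prop-2-en-1-one
Conditions: KOH (50% aq.), EtOH, rt
Reagents that add atoms: none
Why: Claisen–Schmidt condensation as in step 3, here on the bromine-free ketone that serves the lower unit, whose C6 must stay free as the nucleophilic site.

**Step 9**
Reactants: 11 (E)-1-[3,4-bis(benzyloxy)-2-hydroxyphenyl]-3-[4-(benzyloxy)phenyl]prop-2-en-1-one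
Product: 12 (E)-1-[3,4-bis(benzyloxy)-2-hydroxyphenyl]-3-[4-(benzyloxy)phenyl]prop-2-en-1-ol (racemic)
Conditions: NaBH4, CeCl3·7H2O, MeOH/THF, −40 °C; cold NaHCO3 aq.; used crude
Reagents that add atoms: none
Why: Luche 1,2-reduction as in step 4, the racemic carbinol centre again being erased on ionisation in step 10.

**Step 10**
Reactants: 12 (E)-1-[3,4-bis(benzyloxy)-2-hydroxyphenyl]-3-[4-(benzyloxy)phenyl]prop-2-en-1-ol
Product: 14 (2R)-7,8-bis(benzyloxy)-2-[4-(benzyloxy)phenyl]-2H-chromene, via o-quinone methide 13 (not isolated)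
Conditions: 3,3'-bis(2,4,6-triisopropylphenyl)-1,1'-binaphthyl-2,2'-diyl N-triflylphosphoramide (5 mol %; the antipode that gives the (2R)-chromene), toluene, −78 °C; then Et3N
Reagents that add atoms: none
Why: The same chiral Brønsted acid-catalysed ionisation and oxa-6π ring closure as in step 5, here on the bromine-free alcohol and with the mirror-image catalyst, which selects the opposite helical conformer of 13 and so sets C2 as R.

**Step 11**
Reactants: 14 (2R)-7,8-bis(benzyloxy)-2-[4-(benzyloxy)phenyl]-2H-chromene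
Product: 15 (2S,3R,4R)-7,8-bis(benzyloxy)-2-[4-(benzyloxy)phenyl]-3,4-dihydro-2H-chromene-3,4-diol (2,3-trans-3,4-cis)
Conditions: OsO4 (2 mol %), NMO, acetone/H2O, 0 °C to rt
Reagents that add atoms: osmium tetroxide (catalytic oxygen carrier), O=[Os](=O)(=O)=O; N-methylmorpholine N-oxide, C[N+]1([O-])CCOCC1; water, O
Why: Upjohn syn-dihydroxylation, which on flav-3-enes should take place on the face anti to the 2-aryl group and so set C3 and C4 as the 3,4-cis diol trans to ring B.

**Step 12**
Reactants: 15 (2S,3R,4R)-7,8-bis(benzyloxy)-2-[4-(benzyloxy)phenyl]-3,4-dihydro-2H-chromene-3,4-diol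
Product: 16 3,4-cyclic carbonate of 15 (2,3-trans-3,4-cis; CIP 2S,3S,4R, no change in space)
Conditions: CDI, DMAP (cat.), CH2Cl2, rt
Reagents that add atoms: 1,1'-carbonyldiimidazole, O=C(n1ccnc1)n1ccnc1
Why: Carbonylation of a cis-1,2-diol to the five-membered carbonate under non-acidic conditions, which masks both hydroxyls and holds the benzylic C4–O bond against ionisation in step 13.

**Step 13**
Reactants: 10 (2R,3R,4R)-7,8-bis(benzyloxy)-2-[4-(benzyloxy)phenyl]-6-bromo-3,4-epoxy-3,4-dihydro-2H-chromene; 16 3,4-cyclic carbonate of 15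
Product: 17 hexa-O-benzyl bromo dimer carbonate: upper unit (2R,3R,4S), 2,3-cis-3,4-trans, with free 3-hydroxyl and C6 bromine, its C4 bonded to C6 of the lower unit; lower unit as in 16
Conditions: BF3·OEt2 (0.2 equiv), CH2Cl2, −78 °C, slow addition of 10 to 16; NaHCO3 aq.
Reagents that add atoms: none
Why: Friedel–Crafts opening of a benzylic epoxide, the epoxide counterpart of the flavan-4-yl cation couplings of proanthocyanidin synthesis, in which the C4 cation (stabilised by the para benzyloxy group) should be attacked by C6 of 16 (ortho to O7, para to O1, less hindered than the peri position C5) on the face anti to both the C3 oxygen and the C2 aryl group, which sets the upper C4, while the C6 bromine of 10 blocks self-condensation and allows a near-equimolar ratio of the partners.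

**Step 14**
Reactants: 17 hexa-O-benzyl bromo dimer carbonate
Product: 18 (2R,3R,4S)-7,8-bis(benzyloxy)-2-[4-(benzyloxy)phenyl]-6-bromo-4-[(2S,3R,4R)-7,8-bis(benzyloxy)-2-[4-(benzyloxy)phenyl]-3,4-dihydroxy-3,4-dihydro-2H-chromen-6-yl]-3,4-dihydro-2H-chromen-3-ol (hexa-O-benzyl bromo triol)
Conditions: K2CO3 (0.2 equiv), MeOH/THF, rt
Reagents that add atoms: none
Why: Base-catalysed transesterification of the cyclic carbonate with methanol, which touches no stereocentre and leaves the aryl benzyl ethers and the aryl bromide intact.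

**Step 15**
Reactants: 18 hexa-O-benzyl bromo triol
Product: 19 (2R,3R,4S)-2-(4-hydroxyphenyl)-4-[(2S,3R,4R)-3,4,7,8-tetrahydroxy-2-(4-hydroxyphenyl)-3,4-dihydro-2H-chromen-6-yl]-3,4-dihydro-2H-chromene-3,7,8-triol (target)
Conditions: H2 (1 atm), Pd(OH)2/C, NaOAc (1.5 equiv), THF/EtOAc/H2O, rt; filtered under argon
Reagents that add atoms: none
Why: Hydrogenolysis of the six aryl benzyl ethers and of the aryl C–Br bond, with NaOAc taking up the HBr so that the acid-labile benzylic C4–OH of the lower unit is not ionised, under conditions where ArO–CH2Ph and Ar–Br bonds should cleave well before the benzylic C4–OH, C2–O1 and C4–C6 bonds.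

**Compound list**
1 | 1-(2,3,4-trihydroxyphenyl)ethanone (gallacetophenone) | CC(=O)c1ccc(O)c(O)c1O | starting material
2 | 1-[3,4-bis(benzyloxy)-2-hydroxyphenyl]ethanone | CC(=O)c1ccc(OCc2ccccc2)c(OCc2ccccc2)c1O | intermediate
3 | 1-[3,4-bis(benzyloxy)-5-bromo-2-hydroxyphenyl]ethanone | CC(=O)c1cc(Br)c(OCc2ccccc2)c(OCc2ccccc2)c1O | intermediate
4 | 4-(benzyloxy)benzaldehyde | O=Cc1ccc(OCc2ccccc2)cc1 | starting material
5 | (E)-1-[3,4-bis(benzyloxy)-5-bromo-2-hydroxyphenyl]-3-[4-(benzyloxy)phenyl]prop-2-en-1-one | O=C(/C=C/c1ccc(OCc2ccccc2)cc1)c1cc(Br)c(OCc2ccccc2)c(OCc2ccccc2)c1O | intermediate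
6 | (E)-1-[3,4-bis(benzyloxy)-5-bromo-2-hydroxyphenyl]-3-[4-(benzyloxy)phenyl]prop-2-en-1-ol (racemic) | OC(/C=C/c1ccc(OCc2ccccc2)cc1)c1cc(Br)c(OCc2ccccc2)c(OCc2ccccc2)c1O | intermediate
7 | (6Z)-2,3-bis(benzyloxy)-4-bromo-6-[(2E)-3-[4-(benzyloxy)phenyl]prop-2-en-1-ylidene]cyclohexa-2,4-dien-1-one (bromo o-quinone methide, formed in the flask, not isolated) | O=C1/C(=C\C=C\c2ccc(OCc3ccccc3)cc2)C=C(Br)C(OCc2ccccc2)=C1OCc1ccccc1 | intermediate
8 | (2S)-7,8-bis(benzyloxy)-2-[4-(benzyloxy)phenyl]-6-bromo-2H-chromene | c1ccc(COc2ccc([C@H]3Oc4c(cc(Br)c(OCc5ccccc5)c4OCc4ccccc4)C=C3)cc2)cc1 | intermediate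
9 | (2R,3S,4R)-7,8-bis(benzyloxy)-2-[4-(benzyloxy)phenyl]-3,6-dibromo-3,4-dihydro-2H-chromen-4-ol | c1ccc(COc2ccc([C@H]3Oc4c(cc(Br)c(OCc5ccccc5)c4OCc4ccccc4)[C@@H](O)[C@@H]3Br)cc2)cc1 | intermediate
10 | (2R,3R,4R)-7,8-bis(benzyloxy)-2-[4-(benzyloxy)phenyl]-6-bromo-3,4-epoxy-3,4-dihydro-2H-chromene (epoxide cis to the 2-aryl group) | c1ccc(COc2ccc([C@H]3Oc4c(cc(Br)c(OCc5ccccc5)c4OCc4ccccc4)[C@@H](O5)[C@H]35)cc2)cc1 | intermediate
11 | (E)-1-[3,4-bis(benzyloxy)-2-hydroxyphenyl]-3-[4-(benzyloxy)phenyl]prop-2-en-1-one | O=C(/C=C/c1ccc(OCc2ccccc2)cc1)c1ccc(OCc2ccccc2)c(OCc2ccccc2)c1O | intermediate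
12 | (E)-1-[3,4-bis(benzyloxy)-2-hydroxyphenyl]-3-[4-(benzyloxy)phenyl]prop-2-en-1-ol (racemic) | OC(/C=C/c1ccc(OCc2ccccc2)cc1)c1ccc(OCc2ccccc2)c(OCc2ccccc2)c1O | intermediate
13 | (6Z)-2,3-bis(benzyloxy)-6-[(2E)-3-[4-(benzyloxy)phenyl]prop-2-en-1-ylidene]cyclohexa-2,4-dien-1-one (o-quinone methide, formed in the flask, not isolated) | O=C1/C(=C\C=C\c2ccc(OCc3ccccc3)cc2)C=CC(OCc2ccccc2)=C1OCc1ccccc1 | intermediate
14 | (2R)-7,8-bis(benzyloxy)-2-[4-(benzyloxy)phenyl]-2H-chromene | c1ccc(COc2ccc([C@@H]3Oc4c(ccc(OCc5ccccc5)c4OCc4ccccc4)C=C3)cc2)cc1 | intermediate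
15 | (2S,3R,4R)-7,8-bis(benzyloxy)-2-[4-(benzyloxy)phenyl]-3,4-dihydro-2H-chromene-3,4-diol | c1ccc(COc2ccc3c(c2OCc2ccccc2)O[C@@H](c2ccc(OCc4ccccc4)cc2)[C@H](O)[C@@H]3O)cc1 | intermediate
16 | 3,4-cyclic carbonate of 15 (2,3-trans-3,4-cis) | c1ccc(COc2ccc3c(c2OCc2ccccc2)O[C@@H](c2ccc(OCc4ccccc4)cc2)[C@H](OC(=O)O4)[C@@H]34)cc1 | intermediate
17 | hexa-O-benzyl bromo dimer carbonate (upper unit 2R,3R,4S, 2,3-cis-3,4-trans, free 3-OH, 6-bromo, C4 bonded to C6 of the lower unit; lower unit 3,4-cyclic carbonate) | C(c1ccccc1)Oc1ccc([C@H]2Oc3c(cc(Br)c(OCc4ccccc4)c3OCc3ccccc3)[C@H](c3cc4c(c(OCc5ccccc5)c3OCc3ccccc3)O[C@@H](c3ccc(OCc5ccccc5)cc3)[C@H](OC(=O)O5)[C@@H]45)[C@H]2O)cc1 | intermediate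
18 | hexa-O-benzyl bromo triol (upper unit 2R,3R,4S with 6-bromo; lower unit 2S,3R,4R diol) | C(c1ccccc1)Oc1ccc([C@H]2Oc3c(cc(Br)c(OCc4ccccc4)c3OCc3ccccc3)[C@H](c3cc4c(c(OCc5ccccc5)c3OCc3ccccc3)O[C@@H](c3ccc(OCc5ccccc5)cc3)[C@H](O)[C@@H]4O)[C@H]2O)cc1 | intermediate
19 | (2R,3R,4S)-2-(4-hydroxyphenyl)-4-[(2S,3R,4R)-3,4,7,8-tetrahydroxy-2-(4-hydroxyphenyl)-3,4-dihydro-2H-chromen-6-yl]-3,4-dihydro-2H-chromene-3,7,8-triol | Oc1ccc([C@H]2Oc3c(ccc(O)c3O)[C@H](c3cc4c(c(O)c3O)O[C@@H](c3ccc(O)cc3)[C@H](O)[C@@H]4O)[C@H]2O)cc1 | target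

**Total step count:** 15.
**Longest linear sequence:** 10 steps (steps 1, 2, 3, 4, 5, 6, 7, 13, 14, 15).

**Steps most likely to fail**

1. Step 5 (key step). The enantiomeric purity may erode through uncatalysed closure of the very easily ionised alcohol, or through reversible acid opening of the C2–O1 bond of the product. Fallback, setting out from 6: closure without chiral control (AcOH cat., toluene, rt) should give racemic 7,8-bis(benzyloxy)-2-[4-(benzyloxy)phenyl]-6-bromo-2H-chromene F1. Its antipodes are then separated by preparative chromatography on an amylose tris(3,5-dimethylphenylcarbamate) stationary phase. The 2S antipode is 8, where the fallback comes back to the route.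

2. Step 13. Once ionised, the epoxide may rearrange by 1,2-hydride shift to the 3-ketone faster than the benzylated arene captures it, or the arene may enter without facial control. Fallback, setting out from 8, with a stable C4 ether as the electrophile: hydroboration–oxidation (BH3·THF; then NaOH, H2O2) anti to the 2-aryl group should give (2R,3S)-7,8-bis(benzyloxy)-2-[4-(benzyloxy)phenyl]-6-bromochroman-3-ol F2. Dess–Martin periodinane should then give (2R)-7,8-bis(benzyloxy)-2-[4-(benzyloxy)phenyl]-6-bromochroman-3-one F3. LiBH(s-Bu)3 in THF at −78 °C should deliver hydride anti to the 2-aryl group and give the 2,3-cis alcohol (2R,3R)-7,8-bis(benzyloxy)-2-[4-(benzyloxy)phenyl]-6-bromochroman-3-ol F4. DDQ with 2-ethoxyethanol in CH2Cl2 should oxidise the benzylic C4 to (2R,3R,4S)-7,8-bis(benzyloxy)-2-[4-(benzyloxy)phenyl]-6-bromo-4-(2-ethoxyethoxy)chroman-3-ol F5. TMSOTf (cat.) in CH2Cl2 at −78 °C with 16 ionises this ether reversibly, and the arene should again enter anti to the 3-hydroxyl. The fallback comes back to the route at 17 and bypasses 9 and 10.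

3. Step 15. Over-reduction may occur: once the para phenol of the lower unit is unveiled, its benzylic C4–OH bond may undergo hydrogenolysis. Fallback, setting out from 18: TBSOTf and 2,6-lutidine in CH2Cl2 should silylate the three secondary hydroxyls to the hexa-O-benzyl bromo tris(tert-butyldimethylsilyl) ether F6. H2 over Pd(OH)2/C with NaOAc in THF/EtOAc/H2O should then remove the benzyl groups and the bromine to give the hexaphenol tris(tert-butyldimethylsilyl) ether F7, the silyl ether shielding the benzylic C–O bond. TBAF buffered with AcOH in THF at 0 °C under argon should remove the silyl groups. The fallback comes back to the route at 19.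

**Further compounds**
F1 | step 5 | racemic 7,8-bis(benzyloxy)-2-[4-(benzyloxy)phenyl]-6-bromo-2H-chromene | c1ccc(COc2ccc(C3Oc4c(cc(Br)c(OCc5ccccc5)c4OCc4ccccc4)C=C3)cc2)cc1
F2 | step 13 | (2R,3S)-7,8-bis(benzyloxy)-2-[4-(benzyloxy)phenyl]-6-bromochroman-3-ol | c1ccc(COc2ccc([C@H]3Oc4c(cc(Br)c(OCc5ccccc5)c4OCc4ccccc4)C[C@@H]3O)cc2)cc1
F3 | step 13 | (2R)-7,8-bis(benzyloxy)-2-[4-(benzyloxy)phenyl]-6-bromochroman-3-one | c1ccc(COc2ccc([C@H]3Oc4c(cc(Br)c(OCc5ccccc5)c4OCc4ccccc4)CC3=O)cc2)cc1
F4 | step 13 | (2R,3R)-7,8-bis(benzyloxy)-2-[4-(benzyloxy)phenyl]-6-bromochroman-3-ol | c1ccc(COc2ccc([C@H]3Oc4c(cc(Br)c(OCc5ccccc5)c4OCc4ccccc4)C[C@H]3O)cc2)cc1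
F5 | step 13 | (2R,3R,4S)-7,8-bis(benzyloxy)-2-[4-(benzyloxy)phenyl]-6-bromo-4-(2-ethoxyethoxy)chroman-3-ol | c1ccc(COc2ccc([C@H]3Oc4c(cc(Br)c(OCc5ccccc5)c4OCc4ccccc4)[C@H](OCCOCC)[C@H]3O)cc2)cc1
F6 | step 15 | hexa-O-benzyl bromo tris(tert-butyldimethylsilyl) ether of 18 | C(c1ccccc1)Oc1ccc([C@H]2Oc3c(cc(Br)c(OCc4ccccc4)c3OCc3ccccc3)[C@H](c3cc4c(c(OCc5ccccc5)c3OCc3ccccc3)O[C@@H](c3ccc(OCc5ccccc5)cc3)[C@H](O[Si](C)(C)C(C)(C)C)[C@@H]4O[Si](C)(C)C(C)(C)C)[C@H]2O[Si](C)(C)C(C)(C)C)cc1
F7 | step 15 | hexaphenol tris(tert-butyldimethylsilyl) ether of 19 | Oc1ccc([C@H]2Oc3c(ccc(O)c3O)[C@H](c3cc4c(c(O)c3O)O[C@@H](c3ccc(O)cc3)[C@H](O[Si](C)(C)C(C)(C)C)[C@@H]4O[Si](C)(C)C(C)(C)C)[C@H]2O[Si](C)(C)C(C)(C)C)cc1
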